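**Strategy.** Everything rests on cutting both Cα–Cβ bonds of the oxolane (C2–C3 and C4–C5). The ring is a trans-2,5-disubstituted oxolane whose oxygen-bearing carbons C2 and C5 flank an unsubstituted C3–C4 unit; this hidden twofold symmetry leads back to a diglycolic acid bis-imide and a two-carbon bis-electrophile. In the key step the bis-enolate of the bis[(R)-4-benzyloxazolidinone] imide is alkylated twice by ethane-1,2-diyl bis(triflate): both ring C–C bonds and both oxolane stereocentres form in one flask, trans by double auxiliary control. The twofold-symmetric diol is then monotosylated; one arm becomes the trienyl chain, the other the trans-1,2-dioxane acetic acid by chelation-controlled addition, invertive hydroperoxide displacement and oxa-Michael closure.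

Key step: step 4

Remark: oxolane locants are O1, C2 (carries the dioxane) and C5 (carries the chain); dioxane locants are O1, O2, C3 (carries CH2CO2H) and C6 (carries the oxolane).

Step 1
Reactants: 1 ethane-1,2-diol
Product: 2 ethane-1,2-diyl bis(trifluoromethanesulfonate)
Conditions: Tf2O, pyridine, CH2Cl2, −20 to 0 °C
Reagents that add atoms: trifluoromethanesulfonic anhydride, O=S(=O)(OS(=O)(=O)C(F)(F)F)C(F)(F)F
Why: O-sulfonylation of both primary hydroxyls with triflic anhydride and pyridine (sulfonate ester formation) should give the bis-triflate, which is used fresh.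

Step 2
Reactants: 3 (4R)-4-benzyl-1,3-oxazolidin-2-one; 4 1,4-dioxane-2,6-dione (diglycolic anhydride)
Product: 6 2-[2-[(4R)-4-benzyl-2-oxo-1,3-oxazolidin-3-yl]-2-oxoethoxy]acetic acid, via lithium oxazolidinide 5 (not isolated)
Conditions: n-BuLi (1.0 equiv), THF, −78 °C; then 4, −78 to 0 °C; 1 M HCl work-up
Reagents that add atoms: none
Why: ring-opening N-acylation of the lithiated oxazolidinone by the cyclic anhydride (anhydride acylation of an Evans auxiliary) should stop at the mono-imide, because the second carboxyl leaves as an unreactive lithium carboxylate.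

Step 3
Reactants: 6 2-[2-[(4R)-4-benzyl-2-oxo-1,3-oxazolidin-3-yl]-2-oxoethoxy]acetic acid; 3 (4R)-4-benzyl-1,3-oxazolidin-2-one
Product: 8 3,3'-(2,2'-oxydiacetyl)bis[(4R)-4-benzyl-1,3-oxazolidin-2-one], via mixed pivalic anhydride 7 (not isolated)
Conditions: t-BuCOCl, Et3N, THF, −20 °C; then LiCl, 3, −20 °C to rt
Reagents that add atoms: none
Why: activation of the acid as its mixed pivalic anhydride and N-acylation of the oxazolidinone under Et3N/LiCl (one-pot mixed-anhydride acylation of an Evans auxiliary) should place the second (R)-auxiliary on the other glycolyl arm, attack taking place at the less hindered carbonyl.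

Step 4
Reactants: 8 3,3'-(2,2'-oxydiacetyl)bis[(4R)-4-benzyl-1,3-oxazolidin-2-one]; 2 ethane-1,2-diyl bis(trifluoromethanesulfonate)
Product: 11 3,3'-[(2S,5S)-oxolane-2,5-diyldicarbonyl]bis[(4R)-4-benzyl-1,3-oxazolidin-2-one], via disodium bis-enolate 9 (not isolated), via monoalkylated enolate triflate 10 (not isolated)
Conditions: NaN(SiMe3)2 (2.2 equiv), THF, −78 °C (8 added to the base, high dilution); then 2 (1.05 equiv), −78 to −40 °C
Reagents that add atoms: none
Why: Proposed new method: double deprotonation gives the chelated bis-(Z)-sodium enolate 9, one enolate carbon displaces a triflate of 2 in an SN2 step to give 10, and the second enolate is then alkylated intramolecularly by the remaining primary triflate, so that both ring C–C bonds form in one flask. The closest known reactions are the auxiliary-controlled alkylation of glycolate imide enolates (Evans alkylation) and the annulation of chiral succinate dianions with 1,ω-bis-electrophiles; a glycolate bis-enolate and a 1,2-bis-triflate have not been combined in this way. The oxolane closes by a 5-exo-tet C-alkylation in which the enolate double bond is exocyclic to the new ring. Each new stereocentre is controlled by its own auxiliary: the benzyl group of the (R)-oxazolidinone blocks one face of the chelated Z-enolate, the CH2 electrophile enters from the other face, and both carbons become S, which is the trans ring. The step needs C- over O-alkylation and substitution over elimination, which the soft chelated sodium enolates and the non-basic, halogen-free primary bis-triflate should secure, and ring closure over oligomerisation, which the intramolecular second alkylation under dilution should secure. It needs trans over cis, which is secured because both auxiliaries have the same handedness, so that reagent control operates twice in the same sense.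

Step 5
Reactants: 11 3,3'-[(2S,5S)-oxolane-2,5-diyldicarbonyl]bis[(4R)-4-benzyl-1,3-oxazolidin-2-one]
Product: 12 [(2S,5S)-oxolane-2,5-diyl]dimethanol
Conditions: LiBH4, H2O (1 equiv per imide), THF/Et2O, 0 °C
Reagents that add atoms: none
Why: LiBH4 should cleave both N-acyl oxazolidinones reductively to primary alcohols without touching the α-stereocentres, and the auxiliary is recovered (reductive auxiliary removal).

Step 6
Reactants: 12 [(2S,5S)-oxolane-2,5-diyl]dimethanol
Product: 13 [(2S,5S)-5-(hydroxymethyl)oxolan-2-yl]methyl 4-methylbenzenesulfonate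
Conditions: Ag2O, TsCl (1.1 equiv), KI (cat.), CH2Cl2, rt
Reagents that add atoms: 4-methylbenzenesulfonyl chloride, Cc1ccc(cc1)S(=O)(=O)Cl
Why: Ag2O-mediated monotosylation of a symmetrical diol should stop at the mono-sulfonate, and the twofold symmetry makes the two hydroxyls equivalent so that only one mono-tosylate can form.

Step 7
Reactants: 14 pent-4-enal; 15 2-(triphenyl-λ5-phosphanylidene)acetaldehyde
Product: 16 (2E)-hepta-2,6-dienal
Conditions: toluene, 80 °C
Reagents that add atoms: none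
Why: Wittig olefination with the stabilised formyl ylide should give the E-enal.

Step 8
Reactants: 17 (6-hydroxyhexyl)triphenylphosphonium bromide; 16 (2E)-hepta-2,6-dienal
Product: 19 (6Z,8E)-trideca-6,8,12-trien-1-ol, via ylide alkoxide 18 (not isolated)
Conditions: NaN(SiMe3)2 (2.05 equiv), THF, −78 to 0 °C; then 16, −78 °C to rt
Reagents that add atoms: none
Why: Wittig olefination with the non-stabilised ylide under lithium-free conditions should form the new C6=C7 alkene Z under kinetic control, while the E alkene of the enal is carried through unchanged.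

Step 9
Reactants: 19 (6Z,8E)-trideca-6,8,12-trien-1-ol
Product: 20 (5E,7Z)-13-bromotrideca-1,5,7-triene
Conditions: CBr4, PPh3, CH2Cl2, 0 °C
Reagents that add atoms: tetrabromomethane, BrC(Br)(Br)Br
Why: Appel bromination should convert the primary alcohol into the bromide under neutral conditions that leave the triene alone.

Step 10
Reactants: 20 (5E,7Z)-13-bromotrideca-1,5,7-triene; 13 [(2S,5S)-5-(hydroxymethyl)oxolan-2-yl]methyl 4-methylbenzenesulfonate
Product: 23 [(2S,5R)-5-[(7Z,9E)-tetradeca-7,9,13-trien-1-yl]oxolan-2-yl]methanol, via Grignard reagent 21 (not isolated), via chloromagnesium alkoxide 22 (not isolated)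
Conditions: 20, Mg, THF, 40 °C; 13, i-PrMgCl (1.0 equiv), THF, −40 °C; combined, Li2CuCl4 (5 mol %), −40 to 0 °C
Reagents that add atoms: none
Why: copper-catalysed cross-coupling of a Grignard reagent with a primary tosylate should join the chain at the CH2 outside the ring, so both oxolane stereocentres are untouched (the descriptor at C5 changes to R only through the priority change), and the free hydroxyl is masked in the flask as its magnesium alkoxide.

Step 11
Reactants: 23 [(2S,5R)-5-[(7Z,9E)-tetradeca-7,9,13-trien-1-yl]oxolan-2-yl]methanol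
Product: 24 (2S,5R)-5-[(7Z,9E)-tetradeca-7,9,13-trien-1-yl]oxolane-2-carbaldehyde
Conditions: Dess–Martin periodinane, NaHCO3, CH2Cl2, 0 °C to rt; used crude
Reagents that add atoms: none
Why: Dess–Martin oxidation should give the α-alkoxy aldehyde under buffered conditions that do not epimerise C2 and do not touch the alkenes.

Step 12
Reactants: 25 2-(2-bromoethyl)-1,3-dioxolane; 24 (2S,5R)-5-[(7Z,9E)-tetradeca-7,9,13-trien-1-yl]oxolane-2-carbaldehyde
Product: 27 (1S)-3-(1,3-dioxolan-2-yl)-1-[(2S,5R)-5-[(7Z,9E)-tetradeca-7,9,13-trien-1-yl]oxolan-2-yl]propan-1-ol, via Grignard reagent 26 (not isolated)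
Conditions: 25, Mg, THF, 25 °C; then 24, MgBr2·OEt2, CH2Cl2/Et2O, −78 °C
Reagents that add atoms: none
Why: Grignard addition under Cram chelation control, in which magnesium bridges the aldehyde oxygen and ring O1 and the nucleophile enters from the face away from ring C3, should set the carbinol as 1S (syn to O1).

Step 13
Reactants: 27 (1S)-3-(1,3-dioxolan-2-yl)-1-[(2S,5R)-5-[(7Z,9E)-tetradeca-7,9,13-trien-1-yl]oxolan-2-yl]propan-1-ol
Product: 28 (1S)-3-(1,3-dioxolan-2-yl)-1-[(2S,5R)-5-[(7Z,9E)-tetradeca-7,9,13-trien-1-yl]oxolan-2-yl]propyl methanesulfonate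
Conditions: MsCl, Et3N, CH2Cl2, 0 °C
Reagents that add atoms: methanesulfonyl chloride, CS(=O)(=O)Cl
Why: mesylation of the secondary alcohol activates C1 with retention for the later invertive displacement.

Step 14
Reactants: 28 (1S)-3-(1,3-dioxolan-2-yl)-1-[(2S,5R)-5-[(7Z,9E)-tetradeca-7,9,13-trien-1-yl]oxolan-2-yl]propyl methanesulfonate
Product: 29 (1S)-4-oxo-1-[(2S,5R)-5-[(7Z,9E)-tetradeca-7,9,13-trien-1-yl]oxolan-2-yl]butyl methanesulfonate
Conditions: TsOH·H2O (cat.), THF/H2O, 45 °C
Reagents that add atoms: water, O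
Why: acid-catalysed acetal hydrolysis should release the aldehyde, and the secondary mesylate, deactivated by the neighbouring ring oxygen, and the diene should tolerate dilute aqueous acid.

Step 15
Reactants: 29 (1S)-4-oxo-1-[(2S,5R)-5-[(7Z,9E)-tetradeca-7,9,13-trien-1-yl]oxolan-2-yl]butyl methanesulfonate; 30 tert-butyl 2-(triphenyl-λ5-phosphanylidene)acetate
Product: 31 tert-butyl (2E,6S)-6-(methanesulfonyloxy)-6-[(2S,5R)-5-[(7Z,9E)-tetradeca-7,9,13-trien-1-yl]oxolan-2-yl]hex-2-enoate
Conditions: CH2Cl2, rt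
Reagents that add atoms: none
Why: Wittig olefination with the stabilised ester ylide should give the E-enoate as the Michael acceptor, and the tert-butyl ester is chosen because it resists hydroperoxide anion.

Step 16
Reactants: 31 tert-butyl (2E,6S)-6-(methanesulfonyloxy)-6-[(2S,5R)-5-[(7Z,9E)-tetradeca-7,9,13-trien-1-yl]oxolan-2-yl]hex-2-enoate
Product: 33 tert-butyl 2-[(3R,6R)-6-[(2S,5R)-5-[(7Z,9E)-tetradeca-7,9,13-trien-1-yl]oxolan-2-yl]-1,2-dioxan-3-yl]acetate, via hydroperoxide 32 (not isolated)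
Conditions: H2O2 (50% aq., excess), KOH, MeOH/THF, 0 °C to rt
Reagents that add atoms: hydrogen peroxide, OO
Why: SN2 displacement of the secondary mesylate by hydroperoxide anion should invert C6 to R, and the hydroperoxide should then close the 1,2-dioxane by a reversible base-mediated 6-exo-trig oxa-Michael addition through a chair with both ring substituents equatorial, which sets C3 as R (trans).

Step 17
Reactants: 33 tert-butyl 2-[(3R,6R)-6-[(2S,5R)-5-[(7Z,9E)-tetradeca-7,9,13-trien-1-yl]oxolan-2-yl]-1,2-dioxan-3-yl]acetate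
Product: 34 2-[(3R,6R)-6-[(2S,5R)-5-[(7Z,9E)-tetradeca-7,9,13-trien-1-yl]oxolan-2-yl]-1,2-dioxan-3-yl]acetic acid
Conditions: CF3CO2H, CH2Cl2, 0 °C
Reagents that add atoms: none
Why: acidolysis of the tert-butyl ester (loss of 2-methylpropene) should free the acid without base, which avoids retro-oxa-Michael opening and Kornblum–DeLaMare cleavage of the peroxide.

Compound list
1 | ethane-1,2-diol | OCCO | starting material
2 | ethane-1,2-diyl bis(trifluoromethanesulfonate) | FC(F)(F)S(=O)(=O)OCCOS(=O)(=O)C(F)(F)F | intermediate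
3 | (4R)-4-benzyl-1,3-oxazolidin-2-one | O=C1N[C@H](Cc2ccccc2)CO1 | starting material
4 | 1,4-dioxane-2,6-dione (diglycolic anhydride) | O=C1COCC(=O)O1 | starting material
5 | lithium (4R)-4-benzyl-2-oxo-1,3-oxazolidin-3-ide | [Li+].O=C1OC[C@@H](Cc2ccccc2)[N-]1 | intermediate
6 | 2-[2-[(4R)-4-benzyl-2-oxo-1,3-oxazolidin-3-yl]-2-oxoethoxy]acetic acid | O=C1OC[C@@H](Cc2ccccc2)N1C(=O)COCC(=O)O | intermediate
7 | 2-[2-[(4R)-4-benzyl-2-oxo-1,3-oxazolidin-3-yl]-2-oxoethoxy]acetic 2,2-dimethylpropanoic anhydride | O=C1OC[C@@H](Cc2ccccc2)N1C(=O)COCC(=O)OC(=O)C(C)(C)C | intermediate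
8 | 3,3'-(2,2'-oxydiacetyl)bis[(4R)-4-benzyl-1,3-oxazolidin-2-one] | O=C1OC[C@@H](Cc2ccccc2)N1C(=O)COCC(=O)N3[C@H](Cc4ccccc4)COC3=O | intermediate
9 | disodium (1Z,1'Z)-2,2'-oxybis[1-[(4R)-4-benzyl-2-oxo-1,3-oxazolidin-3-yl]ethen-1-olate] | [Na+].[Na+].[O-]/C(=C\O/C=C(\[O-])N1[C@H](Cc2ccccc2)COC1=O)N1[C@H](Cc2ccccc2)COC1=O | intermediate
10 | sodium (1Z)-1-[(4R)-4-benzyl-2-oxo-1,3-oxazolidin-3-yl]-2-[[(2S)-1-[(4R)-4-benzyl-2-oxo-1,3-oxazolidin-3-yl]-1-oxo-4-(trifluoromethanesulfonyloxy)butan-2-yl]oxy]ethen-1-olate | [Na+].[O-]/C(=C\O[C@@H](CCOS(=O)(=O)C(F)(F)F)C(=O)N1[C@H](Cc2ccccc2)COC1=O)N1[C@H](Cc2ccccc2)COC1=O | intermediate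
11 | 3,3'-[(2S,5S)-oxolane-2,5-diyldicarbonyl]bis[(4R)-4-benzyl-1,3-oxazolidin-2-one] | O=C1OC[C@@H](Cc2ccccc2)N1C(=O)[C@@H]3CC[C@@H](C(=O)N4[C@H](Cc5ccccc5)COC4=O)O3 | intermediate
12 | [(2S,5S)-oxolane-2,5-diyl]dimethanol | OC[C@@H]1CC[C@@H](CO)O1 | intermediate
13 | [(2S,5S)-5-(hydroxymethyl)oxolan-2-yl]methyl 4-methylbenzenesulfonate | Cc1ccc(cc1)S(=O)(=O)OC[C@@H]1CC[C@@H](CO)O1 | intermediate
14 | pent-4-enal | C=CCCC=O | starting material
15 | 2-(triphenyl-λ5-phosphanylidene)acetaldehyde | O=CC=P(c1ccccc1)(c1ccccc1)c1ccccc1 | starting material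
16 | (2E)-hepta-2,6-dienal | C=CCC/C=C/C=O | intermediate
17 | (6-hydroxyhexyl)triphenylphosphonium bromide | OCCCCCC[P+](c1ccccc1)(c1ccccc1)c1ccccc1.[Br-] | starting material
18 | sodium 6-(triphenyl-λ5-phosphanylidene)hexan-1-olate | [Na+].[O-]CCCCCC=P(c1ccccc1)(c1ccccc1)c1ccccc1 | intermediate
19 | (6Z,8E)-trideca-6,8,12-trien-1-ol | C=CCC/C=C/C=C\CCCCCO | intermediate
20 | (5E,7Z)-13-bromotrideca-1,5,7-triene | C=CCC/C=C/C=C\CCCCCBr | intermediate
21 | [(6Z,8E)-trideca-6,8,12-trien-1-yl]magnesium bromide | C=CCC/C=C/C=C\CCCCC[Mg]Br | intermediate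
22 | [(2S,5S)-5-[(chloromagnesiooxy)methyl]oxolan-2-yl]methyl 4-methylbenzenesulfonate | Cc1ccc(cc1)S(=O)(=O)OC[C@@H]1CC[C@@H](CO[Mg]Cl)O1 | intermediate
23 | [(2S,5R)-5-[(7Z,9E)-tetradeca-7,9,13-trien-1-yl]oxolan-2-yl]methanol | C=CCC/C=C/C=C\CCCCCC[C@@H]1CC[C@@H](CO)O1 | intermediate
24 | (2S,5R)-5-[(7Z,9E)-tetradeca-7,9,13-trien-1-yl]oxolane-2-carbaldehyde | C=CCC/C=C/C=C\CCCCCC[C@@H]1CC[C@@H](C=O)O1 | intermediate
25 | 2-(2-bromoethyl)-1,3-dioxolane | BrCCC1OCCO1 | starting material
26 | [2-(1,3-dioxolan-2-yl)ethyl]magnesium bromide | Br[Mg]CCC1OCCO1 | intermediate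
27 | (1S)-3-(1,3-dioxolan-2-yl)-1-[(2S,5R)-5-[(7Z,9E)-tetradeca-7,9,13-trien-1-yl]oxolan-2-yl]propan-1-ol | C=CCC/C=C/C=C\CCCCCC[C@@H]1CC[C@@H]([C@@H](O)CCC2OCCO2)O1 | intermediate
28 | (1S)-3-(1,3-dioxolan-2-yl)-1-[(2S,5R)-5-[(7Z,9E)-tetradeca-7,9,13-trien-1-yl]oxolan-2-yl]propyl methanesulfonate | C=CCC/C=C/C=C\CCCCCC[C@@H]1CC[C@@H]([C@@H](OS(C)(=O)=O)CCC2OCCO2)O1 | intermediate
29 | (1S)-4-oxo-1-[(2S,5R)-5-[(7Z,9E)-tetradeca-7,9,13-trien-1-yl]oxolan-2-yl]butyl methanesulfonate | C=CCC/C=C/C=C\CCCCCC[C@@H]1CC[C@@H]([C@@H](OS(C)(=O)=O)CCC=O)O1 | intermediate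
30 | tert-butyl 2-(triphenyl-λ5-phosphanylidene)acetate | CC(C)(C)OC(=O)C=P(c1ccccc1)(c1ccccc1)c1ccccc1 | starting material
31 | tert-butyl (2E,6S)-6-(methanesulfonyloxy)-6-[(2S,5R)-5-[(7Z,9E)-tetradeca-7,9,13-trien-1-yl]oxolan-2-yl]hex-2-enoate | C=CCC/C=C/C=C\CCCCCC[C@@H]1CC[C@@H]([C@@H](OS(C)(=O)=O)CC/C=C/C(=O)OC(C)(C)C)O1 | intermediate
32 | tert-butyl (2E,6R)-6-hydroperoxy-6-[(2S,5R)-5-[(7Z,9E)-tetradeca-7,9,13-trien-1-yl]oxolan-2-yl]hex-2-enoate | C=CCC/C=C/C=C\CCCCCC[C@@H]1CC[C@@H]([C@H](OO)CC/C=C/C(=O)OC(C)(C)C)O1 | intermediate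
33 | tert-butyl 2-[(3R,6R)-6-[(2S,5R)-5-[(7Z,9E)-tetradeca-7,9,13-trien-1-yl]oxolan-2-yl]-1,2-dioxan-3-yl]acetate | C=CCC/C=C/C=C\CCCCCC[C@@H]1CC[C@@H]([C@H]2CC[C@H](CC(=O)OC(C)(C)C)OO2)O1 | intermediate
34 | 2-[(3R,6R)-6-[(2S,5R)-5-[(7Z,9E)-tetradeca-7,9,13-trien-1-yl]oxolan-2-yl]-1,2-dioxan-3-yl]acetic acid | C=CCC/C=C/C=C\CCCCCC[C@@H]1CC[C@@H]([C@H]2CC[C@H](CC(=O)O)OO2)O1 | target

Total step count: 17 steps.
Longest linear sequence: 13 steps (steps 2, 3, 4, 5, 6, 10, 11, 12, 13, 14, 15, 16 and 17, from 3 and 4 to 34).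

Steps most likely to fail

1. Step 4 (proposed new method). What may go wrong: O-alkylation of the enolates, base-induced elimination of the bis-triflate, capture of the pendant triflate by the neighbouring imide carbonyl oxygen, oligomerisation before ring closure, or loss of auxiliary control in the ring-closing alkylation, which would give the cis ring. The fallback uses known chemistry and closes the ring through a C–O bond instead. It sets out from bromide 20. Its Grignard reagent 21 opens commercial (2S)-2-(but-3-en-1-yl)oxirane (C=CCC[C@H]1CO1) at the terminal carbon under CuI catalysis in THF at −30 °C to give (5R,12Z,14E)-nonadeca-1,12,14,18-tetraen-5-ol F1. Mukaiyama aerobic oxidative cyclisation of F1 (Co(modp)2, which is bis(1-morpholinocarbamoyl-4,4-dimethyl-1,3-pentanedionato)cobalt with divalent cobalt, O2, t-BuOOH, i-PrOH, 50 °C) should then close the trans-2,5-disubstituted oxolane, and the route is rejoined at alcohol 23.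

2. Step 16. What may go wrong: E2 elimination of the hindered mesylate, and attack of hydroperoxide or methoxide on the enoate, may outrun the slow SN2 step. The fallback installs the O–O bond before the Michael acceptor exists. It sets out from mesylate 28, which with H2O2 and KOH in MeOH should give 2-[(3R)-3-hydroperoxy-3-[(2S,5R)-5-[(7Z,9E)-tetradeca-7,9,13-trien-1-yl]oxolan-2-yl]propyl]-1,3-dioxolane F2. Aqueous TsOH then unmasks the aldehyde, which should close onto the hydroperoxide to give the peroxy-hemiacetal (6R)-6-[(2S,5R)-5-[(7Z,9E)-tetradeca-7,9,13-trien-1-yl]oxolan-2-yl]-1,2-dioxan-3-ol F3. Wittig reaction of F3 with ylide 30, followed by Et2NH in CF3CH2OH to drive the oxa-Michael closure, comes back to the route at ester 33.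

3. Step 12. What may go wrong: incomplete chelation and therefore poor facial selectivity in the addition to the α-alkoxy aldehyde. The fallback sets the carbinol by reduction instead of addition. It sets out from aldehyde 24, to which 26 is added without stereocontrol; this gives 27 mixed with (1R)-3-(1,3-dioxolan-2-yl)-1-[(2S,5R)-5-[(7Z,9E)-tetradeca-7,9,13-trien-1-yl]oxolan-2-yl]propan-1-ol F4. Dess–Martin oxidation of the mixture gives 3-(1,3-dioxolan-2-yl)-1-[(2S,5R)-5-[(7Z,9E)-tetradeca-7,9,13-trien-1-yl]oxolan-2-yl]propan-1-one F5. Felkin–Anh reduction of F5 with LiBH(s-Bu)3 in THF at −78 °C should then return to 27.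

Further compounds
F1 | step 4 | (5R,12Z,14E)-nonadeca-1,12,14,18-tetraen-5-ol | C=CCC/C=C/C=C\CCCCCC[C@@H](O)CCC=C
F2 | step 16 | 2-[(3R)-3-hydroperoxy-3-[(2S,5R)-5-[(7Z,9E)-tetradeca-7,9,13-trien-1-yl]oxolan-2-yl]propyl]-1,3-dioxolane | C=CCC/C=C/C=C\CCCCCC[C@@H]1CC[C@@H]([C@H](OO)CCC2OCCO2)O1
F3 | step 16 | (6R)-6-[(2S,5R)-5-[(7Z,9E)-tetradeca-7,9,13-trien-1-yl]oxolan-2-yl]-1,2-dioxan-3-ol | C=CCC/C=C/C=C\CCCCCC[C@@H]1CC[C@@H]([C@H]2CCC(O)OO2)O1
F4 | step 12 | (1R)-3-(1,3-dioxolan-2-yl)-1-[(2S,5R)-5-[(7Z,9E)-tetradeca-7,9,13-trien-1-yl]oxolan-2-yl]propan-1-ol | C=CCC/C=C/C=C\CCCCCC[C@@H]1CC[C@@H]([C@H](O)CCC2OCCO2)O1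
F5 | step 12 | 3-(1,3-dioxolan-2-yl)-1-[(2S,5R)-5-[(7Z,9E)-tetradeca-7,9,13-trien-1-yl]oxolan-2-yl]propan-1-one | C=CCC/C=C/C=C\CCCCCC[C@@H]1CC[C@@H](C(=O)CCC2OCCO2)O1
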